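The plan removes C2 from the tetrahydrofuran ring (O1, C2 to C5, with the C2 aryl and C3 hydroxymethyl trans and the C5 aryl and C4 hydroxymethyl cis). C2 holds two ring bonds, to O1 and to C3. It can therefore be supplied as a one-carbon 1,1-dipole, the carbon of a chiral aryl-substituted sulfonium ylide. Its partner is the four-atom chain O1–C5–C4–C3 of an alkylidene aroylacetate bearing the C3 silyloxymethyl group. In one operation the (4+1) annulation makes C2–C3 and O1–C2, closes the ring as a 2,3-trans-2,3-dihydrofuran and sets C2 and C3. The liberated C3 hydroxyl then guides hydrogenation of C4=C5.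

Key step: step 10

Remarks before the steps
- **Numbering.** The ring numbering above is used for every ring compound. The target is 2S,3R,4R,5R. The C2 aryl, C4 hydroxymethyl and C5 aryl lie on one face and the C3 hydroxymethyl on the other. With C2 and C3 as the saturated carbons, the annulation product is a 2,3-dihydrofuran (C4=C5).
- **Assumption.** The acceptor is taken to meet the ylide on the same face as an aldehyde does in epoxidation with this thiolane, where the (2R,5R)-sulfide gives (S,S)-stilbene oxide; the same spatial outcome at C2, where aryl outranks C3, would be 2R, so the 2S target calls for the (2S,5S)-thiolane and hence (2R,5R)-hexane-2,5-diol, and if the sense proves opposite the antipodal diol goes through the same steps.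
- **Design of the ylide precursor.** The salt is made as the tetrafluoroborate, because a halide ion can debenzylate this electron-rich benzylsulfonium ion. The ylide is preformed with exactly one equivalent of a potassium amide, so the acceptor, whose γ-CH2 is acidic, never meets free base or a chelating cation.

Step 1
Reactants: 1 syringaldehyde (4-hydroxy-3,5-dimethoxybenzaldehyde)
Product: 2 4-benzyloxy-3,5-dimethoxybenzaldehyde
Conditions: BnBr, K2CO3, DMF, 60 °C
Reagents that add atoms: benzyl bromide, BrCc1ccccc1
Why: Williamson ether synthesis, in which the acidic though flanked syringyl phenoxide is O-benzylated in a dipolar aprotic solvent while the aldehyde is untouched.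

Step 2
Reactants: 2 4-benzyloxy-3,5-dimethoxybenzaldehyde
Product: 3 (4-benzyloxy-3,5-dimethoxyphenyl)methanol
Conditions: NaBH4, MeOH/THF, 0 °C
Reagents that add atoms: none
Why: Borohydride reduction of an aromatic aldehyde, to which aryl methyl and benzyl ethers are inert.

Step 3
Reactants: 3 (4-benzyloxy-3,5-dimethoxyphenyl)methanol
Product: 4 4-benzyloxy-3,5-dimethoxybenzyl bromide
Conditions: PBr3, CH2Cl2, 0 °C
Reagents that add atoms: phosphorus tribromide, BrP(Br)Br
Why: Bromodehydroxylation through the phosphite ester (SN2 by bromide) is routine for 3,4,5-trialkoxybenzyl alcohols, and a short cold reaction avoids Friedel–Crafts self-condensation.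

Step 4
Reactants: 5 (2R,5R)-hexane-2,5-diol
Product: 6 (2R,5R)-hexane-2,5-diyl dimethanesulfonate
Conditions: MsCl, Et3N, CH2Cl2, 0 °C
Reagents that add atoms: methanesulfonyl chloride, CS(=O)(=O)Cl
Why: Sulfonate ester formation takes place at oxygen only, so both carbinol centres keep the R configuration.

Step 5
Reactants: 6 (2R,5R)-hexane-2,5-diyl dimethanesulfonate
Product: 7 (2S,5S)-2,5-dimethylthiolane
Conditions: Na2S·9H2O, EtOH, rt to 40 °C; distillation
Reagents that add atoms: sodium sulfide nonahydrate (Na2S·9H2O), [Na+].[Na+].[S-2]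
Why: Double SN2 displacement by sulfide (intermolecular, then 5-exo-tet) inverts both centres and turns the (R,R)-dimesylate into the trans, twofold-symmetric (S,S)-thiolane.

Step 6
Reactants: 4 4-benzyloxy-3,5-dimethoxybenzyl bromide; 7 (2S,5S)-2,5-dimethylthiolane
Product: 8 S-(4-benzyloxy-3,5-dimethoxybenzyl)-(2S,5S)-2,5-dimethylthiolanium tetrafluoroborate
Conditions: AgBF4, CH2Cl2, 0 °C to rt, dark; precipitation with Et2O
Reagents that add atoms: silver tetrafluoroborate (AgBF4), [Ag+].F[B-](F)(F)F
Why: S-Alkylation of a thioether assisted by halide abstraction, in which the two homotopic lone pairs of the sulfide allow only one salt (sulfur is not a stereocentre) and the non-nucleophilic anion blocks the reverse debenzylation.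

Step 7
Reactants: 9 acetosyringone (1-(4-hydroxy-3,5-dimethoxyphenyl)ethanone)
Product: 10 1-(4-benzyloxy-3,5-dimethoxyphenyl)ethanone
Conditions: BnBr, K2CO3, DMF, 60 °C
Reagents that add atoms: benzyl bromide, BrCc1ccccc1
Why: Williamson ether synthesis as in step 1, since carbonate is too weak a base to enolise the aryl methyl ketone to any harmful extent.

Step 8
Reactants: 10 1-(4-benzyloxy-3,5-dimethoxyphenyl)ethanone
Product: 11 methyl 3-(4-benzyloxy-3,5-dimethoxyphenyl)-3-oxopropanoate
Conditions: NaH, (MeO)2CO, THF, reflux; then aq HCl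
Reagents that add atoms: dimethyl carbonate, COC(=O)OC
Why: Crossed Claisen condensation (C-methoxycarbonylation of the ketone enolate), pulled to completion by irreversible deprotonation of the β-keto ester formed.

Step 9
Reactants: 11 methyl 3-(4-benzyloxy-3,5-dimethoxyphenyl)-3-oxopropanoate; 12 (tert-butyldimethylsilyloxy)acetaldehyde
Product: 13 methyl 2-(4-benzyloxy-3,5-dimethoxybenzoyl)-4-(tert-butyldimethylsilyloxy)but-2-enoate (E/Z mixture)
Conditions: piperidine (cat.), AcOH (cat.), 4 Å MS, CH2Cl2, 0 °C to rt
Reagents that add atoms: none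
Why: Knoevenagel condensation under nearly neutral piperidinium acetate catalysis with water removal, which limits double addition and alkene migration, and whose E/Z outcome is irrelevant because step 10 erases it.

Step 10
Reactants: 8 S-(4-benzyloxy-3,5-dimethoxybenzyl)-(2S,5S)-2,5-dimethylthiolanium tetrafluoroborate; 13 methyl 2-(4-benzyloxy-3,5-dimethoxybenzoyl)-4-(tert-butyldimethylsilyloxy)but-2-enoate
Product: 16 methyl (2S,3R)-2,5-bis(4-benzyloxy-3,5-dimethoxyphenyl)-3-[(tert-butyldimethylsilyloxy)methyl]-2,3-dihydrofuran-4-carboxylate, via sulfonium benzylide 14 (not isolated), via betaine enolate 15 (not isolated)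
Conditions: KN(SiMe3)2 (1.0 equiv to 8), THF, −78 °C; then 13, −78 °C to rt
Reagents that add atoms: none
Why: The preformed benzylide 14 adds in the 1,4 sense to the doubly activated alkene of 13 and forges C2–C3, giving zwitterion 15 whose keto ester enolate is planar at C4, so both alkene isomers of 13 converge. The ketone enolate oxygen then expels the thiolane from benzylic C2 in a 5-exo-tet SN2 closure that makes O1–C2 and the ring; should carbon close first (3-exo-tet), the donor–acceptor cyclopropane carries an electron-rich aryl donor and two acceptors and should pass into the same heterocycle by Cloke–Wilson rearrangement. The closest known reaction type is the (4+1) annulation of sulfonium ylides with alkylidene 1,3-dicarbonyl compounds to trans-2,3-dihydrofurans, and the chiral-sulfide control is carried over from ylide epoxidation and cyclopropanation. C2 is controlled by the thiolane: the ylide carbon turns its aryl group away from the ring, the ring methyl cis to it screens one face, and attack on the open face followed by inversion at C2 should give 2S from the (S,S)-sulfide. C3 is controlled relative to C2 by the anti betaine, in which aryl and silyloxymethyl avoid each other and which reaches the closure geometry most easily, so the 2,3-trans (3R) product results. The step needs conjugate addition rather than γ-deprotonation and O- rather than C-closure: the first is served by the absence of free base and the low temperature, the second by precipitation of KBF4, which leaves an unchelated enolate free to turn its ketone oxygen toward C2, while closure through the ester oxygen would give a far less stable ketene acetal.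

Step 11
Reactants: 16 methyl (2S,3R)-2,5-bis(4-benzyloxy-3,5-dimethoxyphenyl)-3-[(tert-butyldimethylsilyloxy)methyl]-2,3-dihydrofuran-4-carboxylate
Product: 17 methyl (2S,3R)-2,5-bis(4-benzyloxy-3,5-dimethoxyphenyl)-3-(hydroxymethyl)-2,3-dihydrofuran-4-carboxylate
Conditions: HF·pyridine, pyridine, THF, 0 °C to rt
Reagents that add atoms: none
Why: Fluoride cleavage of a primary silyl ether in a buffered, mildly acidic medium forms no free alkoxide, which avoids lactonisation onto the C4 ester and leaves the vinylogous carbonate and the benzylic C2–O1 bond intact.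

Step 12
Reactants: 17 methyl (2S,3R)-2,5-bis(4-benzyloxy-3,5-dimethoxyphenyl)-3-(hydroxymethyl)-2,3-dihydrofuran-4-carboxylate
Product: 18 methyl (2S,3R,4S,5R)-2,5-bis(4-benzyloxy-3,5-dimethoxyphenyl)-3-(hydroxymethyl)tetrahydrofuran-4-carboxylate (C2 aryl, C4 ester, C5 aryl on one face; C3 hydroxymethyl on the other)
Conditions: [Ir(cod)(PCy3)(py)]PF6 (cat.), H2 (50 bar), dry CH2Cl2, rt
Reagents that add atoms: none
Why: Hydroxyl-directed homogeneous hydrogenation with Crabtree's catalyst, in which the homoallylic C3 hydroxymethyl binds the cationic iridium and both hydrogens are delivered syn to the face it occupies, pushing the ester (4S) and the C5 aryl (5R) onto the face of the C2 aryl, while benzyl ethers are not cleaved by this catalyst.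

Step 13
Reactants: 18 methyl (2S,3R,4S,5R)-2,5-bis(4-benzyloxy-3,5-dimethoxyphenyl)-3-(hydroxymethyl)tetrahydrofuran-4-carboxylate
Product: 19 [(2S,3R,4R,5R)-2,5-bis(4-benzyloxy-3,5-dimethoxyphenyl)tetrahydrofuran-3,4-diyl]dimethanol
Conditions: LiAlH4, THF, 0 °C; aqueous work-up
Reagents that add atoms: none
Why: Ester reduction by LiAlH4 is faster than enolisation at 0 °C, so C4 keeps its geometry (the descriptor changes from 4S to 4R only through the priority change from ester to hydroxymethyl).

Step 14
Reactants: 19 [(2S,3R,4R,5R)-2,5-bis(4-benzyloxy-3,5-dimethoxyphenyl)tetrahydrofuran-3,4-diyl]dimethanol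
Product: 20 (2S,3R,4R,5R)-2,5-bis(4-hydroxy-3,5-dimethoxyphenyl)-3,4-bis(hydroxymethyl)tetrahydrofuran (target CNP0170897.6)
Conditions: H2 (1 atm), 10% Pd/C, EtOAc/MeOH, rt, stopped at full debenzylation
Reagents that add atoms: none
Why: Catalytic hydrogenolysis of aryl benzyl ethers in neutral solvent at atmospheric pressure is much faster than cleavage of the ring C2–O1 and C5–O1 bonds and touches no stereocentre.

Compound list
1 | syringaldehyde | COc1cc(C=O)cc(OC)c1O | starting material
2 | 4-benzyloxy-3,5-dimethoxybenzaldehyde | COc1cc(C=O)cc(OC)c1OCc2ccccc2 | intermediate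
3 | (4-benzyloxy-3,5-dimethoxyphenyl)methanol | COc1cc(CO)cc(OC)c1OCc2ccccc2 | intermediate
4 | 4-benzyloxy-3,5-dimethoxybenzyl bromide | COc1cc(CBr)cc(OC)c1OCc2ccccc2 | intermediate
5 | (2R,5R)-hexane-2,5-diol | C[C@@H](O)CC[C@@H](C)O | starting material
6 | (2R,5R)-hexane-2,5-diyl dimethanesulfonate | C[C@@H](OS(C)(=O)=O)CC[C@@H](C)OS(C)(=O)=O | intermediate
7 | (2S,5S)-2,5-dimethylthiolane | C[C@H]1CC[C@H](C)S1 | intermediate
8 | S-(4-benzyloxy-3,5-dimethoxybenzyl)-(2S,5S)-2,5-dimethylthiolanium tetrafluoroborate | C[C@H]1CC[C@H](C)[S+]1Cc2cc(OC)c(OCc3ccccc3)c(OC)c2.F[B-](F)(F)F | intermediate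
9 | acetosyringone | CC(=O)c1cc(OC)c(O)c(OC)c1 | starting material
10 | 1-(4-benzyloxy-3,5-dimethoxyphenyl)ethanone | CC(=O)c1cc(OC)c(OCc2ccccc2)c(OC)c1 | intermediate
11 | methyl 3-(4-benzyloxy-3,5-dimethoxyphenyl)-3-oxopropanoate | COC(=O)CC(=O)c1cc(OC)c(OCc2ccccc2)c(OC)c1 | intermediate
12 | (tert-butyldimethylsilyloxy)acetaldehyde | O=CCO[Si](C)(C)C(C)(C)C | starting material
13 | methyl 2-(4-benzyloxy-3,5-dimethoxybenzoyl)-4-(tert-butyldimethylsilyloxy)but-2-enoate (E/Z mixture, E isomer drawn) | COC(=O)/C(=C/CO[Si](C)(C)C(C)(C)C)C(=O)c1cc(OC)c(OCc2ccccc2)c(OC)c1 | intermediate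
14 | sulfonium benzylide: (2S,5S)-2,5-dimethylthiolanium 4-benzyloxy-3,5-dimethoxybenzylide | C[C@H]1CC[C@H](C)[S+]1[CH-]c2cc(OC)c(OCc3ccccc3)c(OC)c2 | intermediate
15 | betaine enolate: (2R,3R) adduct with the thiolanium group on C2 and the keto ester enolate on C3 | COc1cc(cc(OC)c1OCc2ccccc2)[C@H]([S+]3[C@@H](C)CC[C@@H]3C)[C@@H](CO[Si](C)(C)C(C)(C)C)C(C(=O)OC)=C([O-])c4cc(OC)c(OCc5ccccc5)c(OC)c4 | intermediate
16 | methyl (2S,3R)-2,5-bis(4-benzyloxy-3,5-dimethoxyphenyl)-3-[(tert-butyldimethylsilyloxy)methyl]-2,3-dihydrofuran-4-carboxylate | COc1cc(cc(OC)c1OCc2ccccc2)[C@H]3OC(c4cc(OC)c(OCc5ccccc5)c(OC)c4)=C(C(=O)OC)[C@@H]3CO[Si](C)(C)C(C)(C)C | intermediate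
17 | methyl (2S,3R)-2,5-bis(4-benzyloxy-3,5-dimethoxyphenyl)-3-(hydroxymethyl)-2,3-dihydrofuran-4-carboxylate | COc1cc(cc(OC)c1OCc2ccccc2)[C@H]3OC(c4cc(OC)c(OCc5ccccc5)c(OC)c4)=C(C(=O)OC)[C@@H]3CO | intermediate
18 | methyl (2S,3R,4S,5R)-2,5-bis(4-benzyloxy-3,5-dimethoxyphenyl)-3-(hydroxymethyl)tetrahydrofuran-4-carboxylate | COc1cc(cc(OC)c1OCc2ccccc2)[C@H]3O[C@@H](c4cc(OC)c(OCc5ccccc5)c(OC)c4)[C@@H](C(=O)OC)[C@@H]3CO | intermediate
19 | [(2S,3R,4R,5R)-2,5-bis(4-benzyloxy-3,5-dimethoxyphenyl)tetrahydrofuran-3,4-diyl]dimethanol | COc1cc(cc(OC)c1OCc2ccccc2)[C@H]3O[C@@H](c4cc(OC)c(OCc5ccccc5)c(OC)c4)[C@@H](CO)[C@@H]3CO | intermediate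
20 | (2S,3R,4R,5R)-2,5-bis(4-hydroxy-3,5-dimethoxyphenyl)-3,4-bis(hydroxymethyl)tetrahydrofuran | COc1cc([C@H]2O[C@@H](c3cc(OC)c(O)c(OC)c3)[C@@H](CO)[C@@H]2CO)cc(OC)c1O | target

Total step count: 14
Longest linear sequence: 9 steps (1, 2, 3, 6, 10, 11, 12, 13, 14)

Steps most likely to fail

1. **Step 10.**
   - What may go wrong: incomplete discrimination between the two faces of the ylide carbon; loss of C2 integrity through reversible addition or ionisation of the electron-rich benzylic C–S bond; proton transfer from the γ-CH2 of the acceptor to the ylide.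
   - Fallback: it sets out from 2 and 11, builds the ring from other bonds, and comes back at 17.
   - Horner–Wadsworth–Emmons olefination of 2 with trimethyl phosphonoacetate (NaH, THF) should give methyl (E)-3-(4-benzyloxy-3,5-dimethoxyphenyl)acrylate F1.
   - Reduction with i-Bu2AlH gives (E)-3-(4-benzyloxy-3,5-dimethoxyphenyl)prop-2-en-1-ol F2, and Ac2O/pyridine gives (E)-3-(4-benzyloxy-3,5-dimethoxyphenyl)allyl acetate F3.
   - Oxidative radical (3+2) annulation of 11 with F3 (Mn(OAc)3, AcOH, 50 °C) forms C3–C4 and O1–C2. The keto ester radical adds to the alkene carbon remote from the aryl group, the benzylic radical is oxidised to the cation, and the enol oxygen closes trans. This gives racemic methyl 2,3-trans-3-(acetoxymethyl)-2,5-bis(4-benzyloxy-3,5-dimethoxyphenyl)-2,3-dihydrofuran-4-carboxylate F4.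
   - Preparative chromatography on a chiral stationary phase delivers the (2S,3R)-acetate F5. Methanolysis (K2CO3, MeOH, 0 °C, where the solvent keeps the C4 ester open) returns 17.

2. **Step 12.**
   - What may go wrong: sluggish hydrogen uptake by the tetrasubstituted push–pull alkene; catalyst deactivation before conversion; leakage through undirected addition on the face of the C2 aryl.
   - Fallback: it sets out from 17 and comes back at 19, with the order of reduction reversed.
   - i-Bu2AlH (CH2Cl2, −78 °C) removes the deactivating ester first and gives [(2S,3R)-2,5-bis(4-benzyloxy-3,5-dimethoxyphenyl)-2,3-dihydrofuran-3,4-diyl]dimethanol F6, an electron-rich aryl enol ether.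
   - F6 is used at once under acid-free handling and hydrogenated with [Ir(cod)(PCy3)(py)]PF6 and H2 in CH2Cl2.
   - Only the face bearing the C3 hydroxymethyl lets both hydroxyls bind one iridium centre, and it is also the face away from the C2 aryl. The same syn delivery should therefore lead directly to 19.

3. **Step 9.**
   - What may go wrong: addition of a second keto ester to the product; migration of the alkene out of conjugation toward the silyl enol ether under amine catalysis.
   - Fallback: it sets out from 11 and comes back at 13 without an aldehyde or an amine.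
   - C-alkylation of 11 with 2-(tert-butyldimethylsilyloxy)ethyl iodide (K2CO3, acetone, reflux) gives methyl 2-(4-benzyloxy-3,5-dimethoxybenzoyl)-4-(tert-butyldimethylsilyloxy)butanoate F7.
   - Selenenylation of its enolate (NaH, PhSeCl, THF, 0 °C) gives the 2-(phenylselanyl) keto ester F8.
   - Oxidation (H2O2, CH2Cl2, 0 °C) gives the selenoxide F9, which undergoes syn elimination toward the only β-hydrogens available, those of the side-chain CH2, to give 13 under neutral conditions.

Further compounds
F1 | step 10 | methyl (E)-3-(4-benzyloxy-3,5-dimethoxyphenyl)acrylate | COC(=O)/C=C/c1cc(OC)c(OCc2ccccc2)c(OC)c1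
F2 | step 10 | (E)-3-(4-benzyloxy-3,5-dimethoxyphenyl)prop-2-en-1-ol | OC/C=C/c1cc(OC)c(OCc2ccccc2)c(OC)c1
F3 | step 10 | (E)-3-(4-benzyloxy-3,5-dimethoxyphenyl)allyl acetate | CC(=O)OC/C=C/c1cc(OC)c(OCc2ccccc2)c(OC)c1
F4 | step 10 | racemic methyl 2,3-trans-3-(acetoxymethyl)-2,5-bis(4-benzyloxy-3,5-dimethoxyphenyl)-2,3-dihydrofuran-4-carboxylate (both enantiomers written) | COc1cc(cc(OC)c1OCc2ccccc2)[C@H]3OC(c4cc(OC)c(OCc5ccccc5)c(OC)c4)=C(C(=O)OC)[C@@H]3COC(C)=O.COc1cc(cc(OC)c1OCc2ccccc2)[C@@H]3OC(c4cc(OC)c(OCc5ccccc5)c(OC)c4)=C(C(=O)OC)[C@H]3COC(C)=O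
F5 | step 10 | methyl (2S,3R)-3-(acetoxymethyl)-2,5-bis(4-benzyloxy-3,5-dimethoxyphenyl)-2,3-dihydrofuran-4-carboxylate | COc1cc(cc(OC)c1OCc2ccccc2)[C@H]3OC(c4cc(OC)c(OCc5ccccc5)c(OC)c4)=C(C(=O)OC)[C@@H]3COC(C)=O
F6 | step 12 | [(2S,3R)-2,5-bis(4-benzyloxy-3,5-dimethoxyphenyl)-2,3-dihydrofuran-3,4-diyl]dimethanol | COc1cc(cc(OC)c1OCc2ccccc2)[C@H]3OC(c4cc(OC)c(OCc5ccccc5)c(OC)c4)=C(CO)[C@@H]3CO
F7 | step 9 | methyl 2-(4-benzyloxy-3,5-dimethoxybenzoyl)-4-(tert-butyldimethylsilyloxy)butanoate (racemic, labile centre) | COC(=O)C(CCO[Si](C)(C)C(C)(C)C)C(=O)c1cc(OC)c(OCc2ccccc2)c(OC)c1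
F8 | step 9 | methyl 2-(4-benzyloxy-3,5-dimethoxybenzoyl)-4-(tert-butyldimethylsilyloxy)-2-(phenylselanyl)butanoate (racemic) | COC(=O)C(CCO[Si](C)(C)C(C)(C)C)([Se]c1ccccc1)C(=O)c2cc(OC)c(OCc3ccccc3)c(OC)c2
F9 | step 9 | selenoxide of F8 (formed and consumed in the flask) | COC(=O)C(CCO[Si](C)(C)C(C)(C)C)([Se](=O)c1ccccc1)C(=O)c2cc(OC)c(OCc3ccccc3)c(OC)c2
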